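**Plan**

- Retrosynthesis: first cut the six benzyl C–O bonds and the diphenylmethylene ketal; then, in one operation, the ring B C1–C(=O) bond and the C(=O)–O3 bond to ring A; last, the ring C acyl–O4 bond of ring B.
- Enabling feature: the ester carbon between ring B C1 and the meta oxygen O3 of ring A is a single carbon flanked by an aryl carbon and a phenolic oxygen, which is carbon monoxide. Ring B C1 has two ortho hydrogens, so ring B can enter as an unhindered 4-iodo-2,6-dioxygenated phenyl ester with no carboxyl group of its own.
- Forward, ring B–C fragment: 2,6-dihydroxybenzaldehyde is benzylated twice, converted to the phenol by Baeyer–Villiger oxidation, iodinated para to the hydroxyl and esterified with tribenzylgallic acid (ring C).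
- Forward, ring A and union: gallic acid becomes its benzyl ester and 3,4-diphenylmethylene ketal, which leaves one meta hydroxyl; the two fragments are joined with CO under palladium catalysis, and one hydrogenolysis releases the target.
- No ring is formed and the target has no stereocentre, so no stereocontrol is required.

Key step: step 7

Remark on the chemistry: depside acyl groups can migrate between neighbouring phenolic oxygens once these are free, so the final deprotection and isolation are planned neutral, aprotic and without heating.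

**Route**

Step 1
Reactants: 1 2,6-dihydroxybenzaldehyde; 2 benzyl bromide
Product: 3 2,6-bis(benzyloxy)benzaldehyde
Conditions: BnBr (2.2 equiv in all), K2CO3, DMF, 60 °C
Reagents that add atoms: benzyl bromide, BrCc1ccccc1
Why: Double Williamson ether synthesis, in which K2CO3 deprotonates both phenols and each phenoxide displaces bromide from one molecule of the primary benzylic halide, so two equivalents of benzyl bromide are consumed while the aldehyde is untouched.

Step 2
Reactants: 3 2,6-bis(benzyloxy)benzaldehyde
Product: 5 2,6-bis(benzyloxy)phenol, via 2,6-bis(benzyloxy)phenyl formate 4 (not isolated)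
Conditions: mCPBA, CH2Cl2, 0 °C to rt; aq. NaHCO3 wash; then K2CO3 (cat.), MeOH, rt
Reagents that add atoms: mCPBA, O=C(OO)c1cccc(Cl)c1
Why: Baeyer–Villiger (Dakin-type) oxidation, in which the electron-rich 2,6-dialkoxyaryl group migrates in the Criegee intermediate to give the aryl formate, and base-catalysed methanolysis then frees the phenol without touching the benzyl ethers.

Step 3
Reactants: 5 2,6-bis(benzyloxy)phenol
Product: 6 2,6-bis(benzyloxy)-4-iodophenol
Conditions: BnMe3N+ ICl2−, NaHCO3, CH2Cl2/MeOH, rt
Reagents that add atoms: benzyltrimethylammonium dichloroiodate, C[N+](C)(C)Cc1ccccc1.Cl[I-]Cl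
Why: Electrophilic aromatic iodination, in which the bicarbonate-buffered phenol oxygen is the strongest donor and both its ortho positions are blocked, so iodine should enter at C4, para to the hydroxyl.

Step 4
Reactants: 6 2,6-bis(benzyloxy)-4-iodophenol; 7 3,4,5-tris(benzyloxy)benzoic acid
Product: 8 2,6-bis(benzyloxy)-4-iodophenyl 3,4,5-tris(benzyloxy)benzoate
Conditions: DCC, DMAP (cat.), CH2Cl2, 0 °C to rt
Reagents that add atoms: none
Why: Steglich esterification, in which DMAP converts the O-acylisourea of 7 into an acylpyridinium reactive enough to acylate the phenol flanked by two benzyloxy groups, the aryl iodide being inert.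

Step 5
Reactants: 9 gallic acid; 2 benzyl bromide
Product: 10 benzyl 3,4,5-trihydroxybenzoate
Conditions: BnBr (1.0 equiv), KHCO3, DMF, rt to 40 °C
Reagents that add atoms: none
Why: Carboxylate O-alkylation (SN2), in which KHCO3 deprotonates only the carboxylic acid, so benzyl bromide esterifies it and the three much less acidic phenols stay free.

Step 6
Reactants: 10 benzyl 3,4,5-trihydroxybenzoate; 11 dichlorodiphenylmethane
Product: 12 benzyl 7-hydroxy-2,2-diphenyl-1,3-benzodioxole-5-carboxylate
Conditions: K2CO3, MeCN, rt
Reagents that add atoms: none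
Why: Ketal formation by double nucleophilic substitution, in which only two neighbouring hydroxyls can close the five-membered dioxole on the diaryl dichloride and the 3,4- and 4,5-pairs are equivalent by symmetry, so exactly one meta hydroxyl remains.

Step 7
Reactants: 8 2,6-bis(benzyloxy)-4-iodophenyl 3,4,5-tris(benzyloxy)benzoate; 12 benzyl 7-hydroxy-2,2-diphenyl-1,3-benzodioxole-5-carboxylate
Product: 13 benzyl 7-{3,5-bis(benzyloxy)-4-[3,4,5-tris(benzyloxy)benzoyloxy]benzoyloxy}-2,2-diphenyl-1,3-benzodioxole-5-carboxylate
Conditions: CO (1 atm), Pd(OAc)2 (5 mol%), Xantphos (6 mol%), Et3N, toluene, 80 °C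
Reagents that add atoms: carbon monoxide, [C-]#[O+]
Why: Zerovalent palladium formed from Pd(OAc)2 and Xantphos adds oxidatively into the C–I bond of 8, carbon monoxide inserts to give an aroylpalladium iodide, and the phenol of 12, deprotonated by Et3N, replaces iodide on palladium and leaves by reductive elimination as the aryl ester, so the ring B C1–carbonyl bond and the carbonyl–O bond to ring A form in one operation. The closest known reaction type is the palladium-catalysed aryloxycarbonylation of aryl iodides with CO and phenols, applied here to a new pair of partners. No ring closes and no stereocentre is created. The selectivity needed is chemoselectivity, namely capture of the aroylpalladium by the phenol of 12 and not acyl exchange at the ring B–ring C aryl ester already present. It is secured by 12 carrying the only free hydroxyl in the mixture, by the non-nucleophilic tertiary amine base that keeps the phenoxide concentration low, and by the two benzyloxy groups that flank the ester oxygen on ring B. The iodide sits between two ring hydrogens, so oxidative addition and CO insertion are unhindered.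

Step 8
Reactants: 13 benzyl 7-{3,5-bis(benzyloxy)-4-[3,4,5-tris(benzyloxy)benzoyloxy]benzoyloxy}-2,2-diphenyl-1,3-benzodioxole-5-carboxylate
Product: 14 3-{[3,5-dihydroxy-4-(3,4,5-trihydroxybenzoyloxy)benzoyl]oxy}-4,5-dihydroxybenzoic acid
Conditions: H2 (1 atm), 10% Pd/C, THF, rt
Reagents that add atoms: none
Why: Heterogeneous catalytic hydrogenolysis, in which the five benzyl ethers, the benzyl ester and the doubly benzylic diphenylmethylene ketal all offer benzylic C–O bonds to Pd/C, whereas the two aryl ester links have none and should persist.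

**Compound list**

1 | 2,6-dihydroxybenzaldehyde | O=Cc1c(O)cccc1O | starting material
2 | benzyl bromide | BrCc1ccccc1 | starting material
3 | 2,6-bis(benzyloxy)benzaldehyde | O=Cc1c(OCc2ccccc2)cccc1OCc1ccccc1 | intermediate
4 | 2,6-bis(benzyloxy)phenyl formate | O=COc1c(OCc2ccccc2)cccc1OCc1ccccc1 | intermediate
5 | 2,6-bis(benzyloxy)phenol | Oc1c(OCc2ccccc2)cccc1OCc1ccccc1 | intermediate
6 | 2,6-bis(benzyloxy)-4-iodophenol | Oc1c(OCc2ccccc2)cc(I)cc1OCc1ccccc1 | intermediate
7 | 3,4,5-tris(benzyloxy)benzoic acid | O=C(O)c1cc(OCc2ccccc2)c(OCc2ccccc2)c(OCc2ccccc2)c1 | starting material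
8 | 2,6-bis(benzyloxy)-4-iodophenyl 3,4,5-tris(benzyloxy)benzoate | Ic1cc(OCc2ccccc2)c(OC(=O)c2cc(OCc3ccccc3)c(OCc3ccccc3)c(OCc3ccccc3)c2)c(OCc2ccccc2)c1 | intermediate
9 | gallic acid (3,4,5-trihydroxybenzoic acid) | O=C(O)c1cc(O)c(O)c(O)c1 | starting material
10 | benzyl 3,4,5-trihydroxybenzoate | O=C(OCc1ccccc1)c1cc(O)c(O)c(O)c1 | intermediate
11 | dichlorodiphenylmethane | ClC(Cl)(c1ccccc1)c1ccccc1 | starting material
12 | benzyl 7-hydroxy-2,2-diphenyl-1,3-benzodioxole-5-carboxylate | O=C(OCc1ccccc1)c1cc(O)c2OC(c3ccccc3)(c3ccccc3)Oc2c1 | intermediate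
13 | benzyl 7-{3,5-bis(benzyloxy)-4-[3,4,5-tris(benzyloxy)benzoyloxy]benzoyloxy}-2,2-diphenyl-1,3-benzodioxole-5-carboxylate | O=C(OCc1ccccc1)c1cc(OC(=O)c2cc(OCc3ccccc3)c(OC(=O)c3cc(OCc4ccccc4)c(OCc4ccccc4)c(OCc4ccccc4)c3)c(OCc3ccccc3)c2)c2OC(c3ccccc3)(c3ccccc3)Oc2c1 | intermediate
14 | 3-{[3,5-dihydroxy-4-(3,4,5-trihydroxybenzoyloxy)benzoyl]oxy}-4,5-dihydroxybenzoic acid | O=C(O)c1cc(O)c(O)c(OC(=O)c2cc(O)c(OC(=O)c3cc(O)c(O)c(O)c3)c(O)c2)c1 | target

**Step count and risks**

Total step count: 8. Longest linear sequence: 6 steps (steps 1, 2, 3, 4, 7, 8).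

The three steps most likely to fail:

The carbonylative coupling (step 7) is the most exposed. The ring A phenoxide may exchange acyl groups with the ring B–ring C ester already present, and slow capture of the aroylpalladium by a hindered, electron-poor phenol would leave room for reduction of the C–I bond. The fallback separates carbonylation from ester formation. Setting out from 8, 2,4,6-trichlorophenyl formate with Pd(OAc)2, Xantphos and Et3N in toluene at rt (the formate releases CO and its phenol in the flask) should give the activated ester 2,4,6-trichlorophenyl 3,5-bis(benzyloxy)-4-[3,4,5-tris(benzyloxy)benzoyloxy]benzoate F1. Acyl transfer from F1 to phenol 12 with Et3N and catalytic DMAP in THF at rt then comes back to the route at 13. The ring B carbonyl carbon still comes from CO and the same two bonds are made, but the activated ester is far more electrophilic than the ring B–ring C ester, so exchange at the latter should not compete.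

The iodination (step 3) may lose regiocontrol, with attack at C3 (ortho and para to the two benzyloxy groups) instead of C4, or the electron-rich phenol may couple oxidatively para to para. The fallback uses the ease of oxidation instead of fighting it and places the leaving group through oxygen. Setting out from 5, Teuber oxidation with (KO3S)2NO in buffered aqueous acetone should give 2,6-bis(benzyloxy)-1,4-benzoquinone F2. Reduction with Na2S2O4 gives 2,6-bis(benzyloxy)benzene-1,4-diol F3. PhNTf2 and Et3N in CH2Cl2 should sulfonylate the unhindered hydroxyl, not the one flanked by two benzyloxy groups, to give 3,5-bis(benzyloxy)-4-hydroxyphenyl trifluoromethanesulfonate F4. Steglich esterification with 7 (DCC, DMAP) gives 2,6-bis(benzyloxy)-4-(trifluoromethanesulfonyloxy)phenyl 3,4,5-tris(benzyloxy)benzoate F5. F5 then takes the place of 8 in the carbonylation with 12 (CO, Pd(OAc)2, Xantphos, Et3N, toluene, 80 °C; aryl triflates undergo the same aryloxycarbonylation), and the route is rejoined at 13.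

The global hydrogenolysis (step 8) may stall at the diaryl ketal, which is cleaved more slowly than the benzyl groups. The long exposure then needed would favour galloyl migration between neighbouring oxygens of the liberated polyphenol. The fallback removes the ketal by a different mechanism first. Setting out from 13, aqueous AcOH (80%) at 80 °C should hydrolyse the ketal to benzyl 3-{3,5-bis(benzyloxy)-4-[3,4,5-tris(benzyloxy)benzoyloxy]benzoyloxy}-4,5-dihydroxybenzoate F6. A short hydrogenolysis of the six benzyl groups (H2, 10% Pd/C, THF, rt) then arrives at 14.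

**Further compounds**

F1 | step 7 | 2,4,6-trichlorophenyl 3,5-bis(benzyloxy)-4-[3,4,5-tris(benzyloxy)benzoyloxy]benzoate | O=C(Oc1c(Cl)cc(Cl)cc1Cl)c1cc(OCc2ccccc2)c(OC(=O)c2cc(OCc3ccccc3)c(OCc3ccccc3)c(OCc3ccccc3)c2)c(OCc2ccccc2)c1
F2 | step 3 | 2,6-bis(benzyloxy)-1,4-benzoquinone | O=C1C=C(OCc2ccccc2)C(=O)C(OCc2ccccc2)=C1
F3 | step 3 | 2,6-bis(benzyloxy)benzene-1,4-diol | Oc1cc(OCc2ccccc2)c(O)c(OCc2ccccc2)c1
F4 | step 3 | 3,5-bis(benzyloxy)-4-hydroxyphenyl trifluoromethanesulfonate | O=S(=O)(Oc1cc(OCc2ccccc2)c(O)c(OCc2ccccc2)c1)C(F)(F)F
F5 | step 3 | 2,6-bis(benzyloxy)-4-(trifluoromethanesulfonyloxy)phenyl 3,4,5-tris(benzyloxy)benzoate | O=C(Oc1c(OCc2ccccc2)cc(OS(=O)(=O)C(F)(F)F)cc1OCc1ccccc1)c1cc(OCc2ccccc2)c(OCc2ccccc2)c(OCc2ccccc2)c1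
F6 | step 8 | benzyl 3-{3,5-bis(benzyloxy)-4-[3,4,5-tris(benzyloxy)benzoyloxy]benzoyloxy}-4,5-dihydroxybenzoate | O=C(OCc1ccccc1)c1cc(O)c(O)c(OC(=O)c2cc(OCc3ccccc3)c(OC(=O)c3cc(OCc4ccccc4)c(OCc4ccccc4)c(OCc4ccccc4)c3)c(OCc3ccccc3)c2)c1
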